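## Retrosynthetic overview

1. Feature: in the hexasubstituted ring A, C4a is the only carbon without a substituent and lies between C8a (bearing O1) and C5 (bearing the 5-OH). Because C6 and C8 both carry prenyl, these two flanking oxygens are equivalent in a ring A building block.
2. Key disconnection C4–C4a: a photo-Fries 1,3-acyl shift moves C4 from a temporary aryl ester on one flanking oxygen onto C4a. The phenol set free by the shift then closes ring C in the same flask as O1 by Mitsunobu inversion at C2, and the other flanking oxygen (MOM) becomes the 5-oxygen.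
3. The ester is kept open-chain on purpose. A lactone tying both flanking oxygens together through C2–C3–C4 would be a five-atom meta bridge with H–C4a inside the ring (a dioxa[5]metacyclophane) and could not be closed by lactonisation, so O1–C2 is formed after the acyl shift, not before it.
4. Ester 17 comes from phenol 7 (phloroglucinol, two directed ortho-lithiation/prenylations) and an aroylketene from acid 12 (5-bromovanillin, Stille prenylation). Its (R)-carbinol is set by Noyori transfer hydrogenation and becomes (2S) on inversion.
5. Ring order: rings A and B are bought as arenes; ring C is the only ring formed (step 12); removal of three MOM ethers ends the route.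

Key step: step 12

Remark: flavanone numbering is used (O1, C2, C3, C4, C4a, C5–C8, C8a; primes for ring B); prenyl = 3-methylbut-2-en-1-yl, MOM = methoxymethyl; C2 is S as read from the SMILES; 5-bromovanillin and tributyl(prenyl)stannane are taken as commercial.

## Route

Step 1
Reactants: 1 phloroglucinol
Product: 2 3,5-bis(methoxymethoxy)phenol
Conditions: MOMCl (2 equiv), i-Pr2NEt, DMF/CH2Cl2, 0 °C → rt
Reagents that add atoms: chloromethyl methyl ether (MOMCl), COCCl
Why: MOM ether formation (Williamson-type O-alkylation); with two equivalents the bis-ether should be the main member of the statistical series, and the mono- and tris-ethers are removed by chromatography.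

Step 2
Reactants: 2 3,5-bis(methoxymethoxy)phenol
Product: 3 1-(benzyloxy)-3,5-bis(methoxymethoxy)benzene
Conditions: BnBr, K2CO3, DMF, rt
Reagents that add atoms: benzyl bromide, BrCc1ccccc1
Why: Williamson ether synthesis on the one remaining phenol; benzyl is chosen because it directs ortho-lithiation far less well than OMOM and can later be removed without acid.

Step 3
Reactants: 3 1-(benzyloxy)-3,5-bis(methoxymethoxy)benzene; 4 prenyl bromide
Product: 5 5-(benzyloxy)-1,3-bis(methoxymethoxy)-2-prenylbenzene (prenyl between the two OMOM groups)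
Conditions: n-BuLi, THF, 0 °C; then CuI (10 mol %), 4, −78 °C → rt
Reagents that add atoms: none
Why: Directed ortho-metalation should favour the C–H flanked by two chelating OMOM groups over those next to the benzyl ether, and the aryllithium is alkylated at the primary carbon of the allylic bromide under copper catalysis; any isomer prenylated beside OBn converges on the same compound 6 in step 4.

Step 4
Reactants: 5 5-(benzyloxy)-1,3-bis(methoxymethoxy)-2-prenylbenzene; 4 prenyl bromide
Product: 6 1-(benzyloxy)-3,5-bis(methoxymethoxy)-2,4-diprenylbenzene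
Conditions: n-BuLi, THF, 0 °C; then CuI (10 mol %), 4, −78 °C → rt
Reagents that add atoms: none
Why: Second directed ortho-metalation at one of the two equivalent C–H positions between OBn and OMOM, then the same copper-catalysed allylic substitution; lithiation of a ring C–H between two oxygens should outrun deprotonation of the prenyl CH2.

Step 5
Reactants: 6 1-(benzyloxy)-3,5-bis(methoxymethoxy)-2,4-diprenylbenzene
Product: 7 3,5-bis(methoxymethoxy)-2,4-diprenylphenol
Conditions: lithium 4,4′-di-tert-butylbiphenylide (LiDBB, 2.2 equiv), THF, −78 °C; then H2O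
Reagents that add atoms: none
Why: Reductive debenzylation by single-electron transfer cleaves the benzylic C–O bond to phenoxide and benzyl anion, while the isolated trisubstituted alkenes, the MOM acetals and the electron-rich ring are not reduced at −78 °C; hydrogenolysis is avoided because of the prenyl groups.

Step 6
Reactants: 8 5-bromovanillin
Product: 9 3-bromo-5-methoxy-4-(methoxymethoxy)benzaldehyde
Conditions: MOMCl, i-Pr2NEt, CH2Cl2, 0 °C → rt
Reagents that add atoms: chloromethyl methyl ether (MOMCl), COCCl
Why: MOM ether formation on the acidic phenol para to the aldehyde, masking it for the coupling and ketene steps.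

Step 7
Reactants: 9 3-bromo-5-methoxy-4-(methoxymethoxy)benzaldehyde; 10 tributyl(prenyl)stannane
Product: 11 3-methoxy-4-(methoxymethoxy)-5-prenylbenzaldehyde
Conditions: Pd(PPh3)4 (5 mol %), DMF, 90 °C
Reagents that add atoms: none
Why: Stille coupling of the aryl bromide with the allylic stannane; reductive elimination at the less substituted allyl terminus should give the linear prenyl group, and the aldehyde and MOM ether are inert.

Step 8
Reactants: 11 3-methoxy-4-(methoxymethoxy)-5-prenylbenzaldehyde
Product: 12 3-methoxy-4-(methoxymethoxy)-5-prenylbenzoic acid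
Conditions: NaClO2, NaH2PO4, 2-methyl-2-butene (large excess), t-BuOH/H2O, rt
Reagents that add atoms: sodium chlorite, [Na+].[O-]Cl=O
Why: Pinnick oxidation of the aldehyde to the acid; the excess alkene scavenger removes HOCl so that the prenyl double bond and the electron-rich ring should not be chlorinated.

Step 9
Reactants: 12 3-methoxy-4-(methoxymethoxy)-5-prenylbenzoic acid; 13 Meldrum's acid
Product: 14 5-{hydroxy[3-methoxy-4-(methoxymethoxy)-5-prenylphenyl]methylidene}-2,2-dimethyl-1,3-dioxane-4,6-dione (enolised acyl Meldrum's acid)
Conditions: DCC, DMAP, CH2Cl2, 0 °C → rt; cold dilute KHSO4 wash, used crude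
Reagents that add atoms: none
Why: Carbodiimide/DMAP C-acylation of Meldrum's acid, a neutral activation that leaves MOM and prenyl untouched.

Step 10
Reactants: 14 acyl Meldrum's acid; 7 3,5-bis(methoxymethoxy)-2,4-diprenylphenol
Product: 16 3,5-bis(methoxymethoxy)-2,4-diprenylphenyl 3-[3-methoxy-4-(methoxymethoxy)-5-prenylphenyl]-3-oxopropanoate, via aroylketene 15 (not isolated)
Conditions: toluene, 90 °C, slow addition of 14 to 7
Reagents that add atoms: none
Why: Thermal fragmentation of the acyl Meldrum's acid releases acetone and CO2 and gives the aroylketene, which the phenol traps at oxygen (ketene acylation) to give the aryl β-keto ester without acid, base or coupling agent.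

Step 11
Reactants: 16 aryl β-keto ester
Product: 17 3,5-bis(methoxymethoxy)-2,4-diprenylphenyl (3R)-3-hydroxy-3-[3-methoxy-4-(methoxymethoxy)-5-prenylphenyl]propanoate
Conditions: RuCl[(R,R)-TsDPEN](p-cymene) (1 mol %), HCO2H/Et3N (5:2), EtOAc, 25 °C
Reagents that add atoms: none
Why: Noyori asymmetric transfer hydrogenation of the aryl ketone; the (R,R)-catalyst should deliver hydride to the face that gives the (R)-carbinol, as it does for acetophenone-type ketones, and the alkenes, the MOM ethers and the aryl ester are left alone in the mildly acidic medium.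

Step 12
Reactants: 17 (R)-β-hydroxy aryl ester
Product: 19 (2S)-5,7-bis(methoxymethoxy)-2-[3-methoxy-4-(methoxymethoxy)-5-prenylphenyl]-6,8-diprenylchroman-4-one, via photo-Fries hydroxy ketone 18 (not isolated)
Conditions: hν (254 nm, quartz flow reactor), degassed MeCN, rt, to full conversion of 17; then PPh3, DIAD, THF added, 0 °C → rt, same flask
Reagents that add atoms: none
Why: Excitation of the aryl ester homolyses the ArO–C(=O) bond to a caged phenoxyl/acyl radical pair that recombines at the only carbon able to rearomatise, C4a (the other ortho carbon and the para carbon carry prenyl), and tautomerises to the hydrogen-bonded o-hydroxyaryl ketone 18; this forms C4–C4a under neutral conditions that should spare the prenyl groups and MOM ethers (photo-Fries rearrangement of an aryl alkanoate). PPh3/DIAD then activates the benzylic (R)-carbinol, and the phenol just liberated by the shift displaces it in a 6-exo-tet closure of ring C (intramolecular Mitsunobu etherification, the known way from 2′-hydroxy-β-hydroxydihydrochalcones to flavanones). No stereocenter is created: C2 is carried through the photolysis untouched because neither radical centre is at C2, and it is inverted from R to S in the SN2 closure. The step needs regioselective acyl migration, which the substitution pattern of ring A secures, and substitution at C2 in preference to ionisation or E1cB elimination, which the fast six-membered closure and the 4′-OMOM group twisted out of conjugation by its two ortho neighbours should favour. Degassing keeps oxygen away from the prenyl groups, and the chelated ketone 18 should be stable to further irradiation.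

Step 13
Reactants: 19 (2S)-tris-MOM flavanone
Product: 20 (2S)-5,7-dihydroxy-2-(4-hydroxy-3-methoxy-5-prenylphenyl)-6,8-diprenylchroman-4-one (target)
Conditions: 3 M aq. HCl/MeOH, 40 °C, stopped at full conversion
Reagents that add atoms: none
Why: Acid-catalysed acetal exchange removes the three MOM ethers as dimethoxymethane; mild acid at moderate temperature is used so that the o-prenylphenols should not cyclise to chromans, and C2, which epimerises only by base-induced ring opening, is kept.

## Compound list

1 | phloroglucinol | Oc1cc(O)cc(O)c1 | starting material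
2 | 3,5-bis(methoxymethoxy)phenol | COCOc1cc(O)cc(OCOC)c1 | intermediate
3 | 1-(benzyloxy)-3,5-bis(methoxymethoxy)benzene | COCOc1cc(OCOC)cc(OCc2ccccc2)c1 | intermediate
4 | prenyl bromide | CC(C)=CCBr | starting material
5 | 5-(benzyloxy)-1,3-bis(methoxymethoxy)-2-prenylbenzene | COCOc1cc(OCc2ccccc2)cc(OCOC)c1CC=C(C)C | intermediate
6 | 1-(benzyloxy)-3,5-bis(methoxymethoxy)-2,4-diprenylbenzene | COCOc1cc(OCc2ccccc2)c(CC=C(C)C)c(OCOC)c1CC=C(C)C | intermediate
7 | 3,5-bis(methoxymethoxy)-2,4-diprenylphenol | COCOc1cc(O)c(CC=C(C)C)c(OCOC)c1CC=C(C)C | intermediate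
8 | 5-bromovanillin | COc1cc(C=O)cc(Br)c1O | starting material
9 | 3-bromo-5-methoxy-4-(methoxymethoxy)benzaldehyde | COCOc1c(Br)cc(C=O)cc1OC | intermediate
10 | tributyl(3-methylbut-2-en-1-yl)stannane | CCCC[Sn](CCCC)(CCCC)CC=C(C)C | starting material
11 | 3-methoxy-4-(methoxymethoxy)-5-prenylbenzaldehyde | COCOc1c(CC=C(C)C)cc(C=O)cc1OC | intermediate
12 | 3-methoxy-4-(methoxymethoxy)-5-prenylbenzoic acid | COCOc1c(CC=C(C)C)cc(C(=O)O)cc1OC | intermediate
13 | Meldrum's acid | CC1(C)OC(=O)CC(=O)O1 | starting material
14 | acyl Meldrum's acid of 12 (enol form) | COCOc1c(CC=C(C)C)cc(C(O)=C2C(=O)OC(C)(C)OC2=O)cc1OC | intermediate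
15 | aroylketene from 14 (not isolated) | COCOc1c(CC=C(C)C)cc(C(=O)C=C=O)cc1OC | intermediate
16 | aryl β-keto ester | COc1cc(C(=O)CC(=O)Oc2cc(OCOC)c(CC=C(C)C)c(OCOC)c2CC=C(C)C)cc(CC=C(C)C)c1OCOC | intermediate
17 | (3R)-β-hydroxy aryl ester (key-step precursor) | COc1cc([C@H](O)CC(=O)Oc2cc(OCOC)c(CC=C(C)C)c(OCOC)c2CC=C(C)C)cc(CC=C(C)C)c1OCOC | intermediate
18 | (3R)-3-hydroxy-1-[2-hydroxy-4,6-bis(methoxymethoxy)-3,5-diprenylphenyl]-3-[3-methoxy-4-(methoxymethoxy)-5-prenylphenyl]propan-1-one (not isolated) | COc1cc([C@H](O)CC(=O)c2c(O)c(CC=C(C)C)c(OCOC)c(CC=C(C)C)c2OCOC)cc(CC=C(C)C)c1OCOC | intermediate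
19 | (2S)-5,7,4′-tris-MOM flavanone (key-step product) | COc1cc([C@@H]2CC(=O)c3c(OCOC)c(CC=C(C)C)c(OCOC)c(CC=C(C)C)c3O2)cc(CC=C(C)C)c1OCOC | intermediate
20 | (2S)-5,7-dihydroxy-2-(4-hydroxy-3-methoxy-5-prenylphenyl)-6,8-diprenylchroman-4-one | COc1cc([C@@H]2CC(=O)c3c(O)c(CC=C(C)C)c(O)c(CC=C(C)C)c3O2)cc(CC=C(C)C)c1O | target

Total step count: 13
Longest linear sequence: 9 steps (steps 1–5, then 10–13)

## Steps most likely to fail

**Step 12.** The radical pair may escape the solvent cage and return phenol 7, and the prenyl groups may react under the light. In the Mitsunobu half, the activated carbinol may eliminate to the chalcone or ionise at the benzylic carbon, eroding the C2 configuration. Fallback (sets out from 7 and 11, comes back at 20), a carbanion acylation followed by chalcone cyclisation and resolution: phenol 7 is capped with MOMCl/i-Pr2NEt to 1,3,5-tris(methoxymethoxy)-2,4-diprenylbenzene F1. Lithiation of its last ring C–H (n-BuLi, THF, 0 °C) and quench with N-methoxy-N-methylacetamide should give 2,4,6-tris(methoxymethoxy)-3,5-diprenylacetophenone F2. Claisen–Schmidt condensation with aldehyde 11 (KOH, EtOH, rt) should give the protected chalcone F3. HCl/MeOH removes the four MOM ethers to the tetrahydroxychalcone F4, which NaOAc in refluxing EtOH cyclises by oxa-Michael addition to the racemic flavanone F5. The (2S)-enantiomer 20 is then separated by preparative HPLC on a chiral stationary phase.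

**Step 11.** The activated aryl ester may transfer its acyl group, or lose ketene, in the amine/formate medium, and hydride delivery to a partly enolised β-keto ester may be poorly face-selective. Fallback (sets out from 14 and 7, comes back at 17), reduction before the ring A phenol is attached and a Steglich esterification in place of ketene trapping: 14 is heated with allyl alcohol in toluene to the allyl β-keto ester F6. The same transfer hydrogenation gives the (R)-allyl β-hydroxy ester F7, which TBSCl/imidazole converts to the silyl ether F8. Pd(PPh3)4/morpholine removes the allyl group (Tsuji–Trost deallylation) to the (R)-β-silyloxy acid F9. EDC/DMAP couples F9 with phenol 7 to the silyl-protected aryl ester F10, and HF·pyridine in THF removes the silyl group to give 17.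

**Step 13.** Protic acid may cyclise the prenyl groups onto the neighbouring free phenols (chroman formation) before all three MOM ethers are gone. Fallback (sets out from 19, comes back at 20), silyl exchange without Brønsted acid: TMSOTf/2,2′-bipyridyl in CH2Cl2 at 0 °C should convert the aryl MOM ethers into the tris(trimethylsilyl) ether F11, and the aryl silyl ethers are then hydrolysed with water/MeOH at rt under neutral conditions to give 20.

## Further compounds

F1 | step 12 | 1,3,5-tris(methoxymethoxy)-2,4-diprenylbenzene | COCOc1cc(OCOC)c(CC=C(C)C)c(OCOC)c1CC=C(C)C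
F2 | step 12 | 1-[2,4,6-tris(methoxymethoxy)-3,5-diprenylphenyl]ethan-1-one | CC(=O)c1c(OCOC)c(CC=C(C)C)c(OCOC)c(CC=C(C)C)c1OCOC
F3 | step 12 | (E)-chalcone, fully MOM-protected | COc1cc(/C=C/C(=O)c2c(OCOC)c(CC=C(C)C)c(OCOC)c(CC=C(C)C)c2OCOC)cc(CC=C(C)C)c1OCOC
F4 | step 12 | (E)-2′,4′,6′,4-tetrahydroxy-3-methoxy-3′,5′,5-triprenylchalcone | COc1cc(/C=C/C(=O)c2c(O)c(CC=C(C)C)c(O)c(CC=C(C)C)c2O)cc(CC=C(C)C)c1O
F5 | step 12 | racemic flavanone (both C2 epimers of the target) | COc1cc(C2CC(=O)c3c(O)c(CC=C(C)C)c(O)c(CC=C(C)C)c3O2)cc(CC=C(C)C)c1O
F6 | step 11 | allyl 3-[3-methoxy-4-(methoxymethoxy)-5-prenylphenyl]-3-oxopropanoate | COc1cc(C(=O)CC(=O)OCC=C)cc(CC=C(C)C)c1OCOC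
F7 | step 11 | allyl (3R)-3-hydroxy-3-[3-methoxy-4-(methoxymethoxy)-5-prenylphenyl]propanoate | COc1cc([C@H](O)CC(=O)OCC=C)cc(CC=C(C)C)c1OCOC
F8 | step 11 | allyl (3R)-3-(tert-butyldimethylsilyloxy)-3-arylpropanoate | COc1cc([C@H](O[Si](C)(C)C(C)(C)C)CC(=O)OCC=C)cc(CC=C(C)C)c1OCOC
F9 | step 11 | (3R)-3-(tert-butyldimethylsilyloxy)-3-[3-methoxy-4-(methoxymethoxy)-5-prenylphenyl]propanoic acid | COc1cc([C@H](O[Si](C)(C)C(C)(C)C)CC(=O)O)cc(CC=C(C)C)c1OCOC
F10 | step 11 | 3,5-bis(methoxymethoxy)-2,4-diprenylphenyl (3R)-3-(tert-butyldimethylsilyloxy)-3-arylpropanoate | COc1cc([C@H](O[Si](C)(C)C(C)(C)C)CC(=O)Oc2cc(OCOC)c(CC=C(C)C)c(OCOC)c2CC=C(C)C)cc(CC=C(C)C)c1OCOC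
F11 | step 13 | (2S)-5,7,4′-tris(trimethylsilyl) ether of the target | COc1cc([C@@H]2CC(=O)c3c(O[Si](C)(C)C)c(CC=C(C)C)c(O[Si](C)(C)C)c(CC=C(C)C)c3O2)cc(CC=C(C)C)c1O[Si](C)(C)C
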